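Assumption: methyl (S)-glycidate, (R)-(−)-linalyl acetate, trimethyl(prop-1-yn-1-yl)silane and 2-vinylfuran are bought; nothing in this route has been run, and selectivities are predictions.

## Retrosynthetic overview

1. Target ⇐ desilylation and C7 methyl addition/acetylation of a right-half ring ketone ⇐ central CH2–CH2 bond by mixed Kolbe electrolysis of two perhydro-1-benzoxepin-6-ylacetic acids.
2. Each bicyclic acid ⇐ one photochemical radical-cation cascade of an acyclic hydroxy alkene acid: oxepane C–O bond first (7-endo), then the cyclohexane C5a–C6 bond (6-exo Giese).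
3. Both acyclic precursors ⇐ B-alkyl Suzuki coupling of one (S,E)-iodoalkene (from methyl (S)-glycidate) with a vinyl partner: an (R)-linalyl acetate fragment (left half) or 2-vinylfuran (right half; furan = masked 4-oxo-2-enoic acid).
4. Stereocentres: C3 bought (glycidate); left C7 bought (linalyl acetate); C5a, C6, C9a set from C3 in the cascade; right C7 set by equatorial methyl addition to the ring ketone.
5. Ring order: in each half the oxepane closes before the cyclohexane in the same operation; the two bicycles are joined afterwards.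

## Route

Step 1
Reactants: 1 methyl (2S)-oxirane-2-carboxylate
Product: 3 trimethyl({2-[(2S)-oxiran-2-yl]propan-2-yl}oxy)silane, via bromomagnesium alkoxide 2 (not isolated)
Conditions: MeMgBr (2.2 equiv), THF, −78 → −30 °C; then TMSCl, −30 → 0 °C
Reagents that add atoms: methylmagnesium bromide C[Mg]Br; chlorotrimethylsilane C[Si](C)(C)Cl
Why: Double Grignard addition to the ester outruns epoxide opening at low temperature and in situ O-silylation blocks Payne rearrangement, so the bought stereocentre is carried over untouched (ester to tertiary carbinol, silyl ether formation).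

Step 2
Reactants: 3 trimethyl({2-[(2S)-oxiran-2-yl]propan-2-yl}oxy)silane; 4 trimethyl(prop-1-yn-1-yl)silane
Product: 7 (3S)-2-methylhept-6-yne-2,3-diol, via propargyllithium 5 (not isolated), via lithium alkoxide 6 (not isolated)
Conditions: 4, n-BuLi, THF, −78 °C; add 3, −78 → 0 °C; then K2CO3, MeOH, rt
Reagents that add atoms: none
Why: The propargyl anion equivalent opens the terminal epoxide by SN2 at its CH2 carbon (no stereocentre involved) and carbonate methanolysis removes the C-silyl and O-silyl groups together (epoxide alkylation, protodesilylation).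

Step 3
Reactants: 7 (3S)-2-methylhept-6-yne-2,3-diol
Product: 9 (3S,6E)-7-iodo-2,6-dimethylhept-6-ene-2,3-diol, via alkenylalane 8 (not isolated)
Conditions: Me3Al (4.5 equiv), Cp2ZrCl2 (0.3 equiv), CH2Cl2, 0 °C → rt; then I2, THF, −30 → 0 °C
Reagents that add atoms: trimethylaluminium C[Al](C)C; iodine II
Why: Negishi zirconium-catalysed syn-carboalumination puts methyl on the internal and aluminium on the terminal alkyne carbon, and iodinolysis with retention gives the E-iodoalkene only; the diol rides through as its aluminium alkoxides.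

Step 4
Reactants: 9 (3S,6E)-7-iodo-2,6-dimethylhept-6-ene-2,3-diol
Product: 10 (3S,6E)-2-hydroxy-7-iodo-2,6-dimethylhept-6-en-3-yl acetate
Conditions: Ac2O, pyridine, DMAP (cat.), CH2Cl2, 0 °C
Reagents that add atoms: acetic anhydride CC(=O)OC(C)=O
Why: Acylation of the secondary carbinol is far faster than that of the adjacent tertiary one (selective esterification).

Step 5
Reactants: 11 (3R)-3,7-dimethylocta-1,6-dien-3-yl acetate
Product: 13 (3R)-6-hydroxy-3-methylhex-1-en-3-yl acetate, via secondary ozonide 12 (not isolated)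
Conditions: O3 (1.0 equiv), CH2Cl2, −78 °C; then NaBH4, MeOH, −78 → 0 °C
Reagents that add atoms: ozone [O-][O+]=O
Why: Ozone attacks the electron-rich trisubstituted alkene much faster than the vinyl group on the acetoxy-bearing quaternary carbon, and borohydride reduces the ozonide to the primary alcohol without touching the tertiary acetate or its stereocentre (chemoselective ozonolysis, reductive work-up).

Step 6
Reactants: 13 (3R)-6-hydroxy-3-methylhex-1-en-3-yl acetate; 10 (3S,6E)-2-hydroxy-7-iodo-2,6-dimethylhept-6-en-3-yl acetate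
Product: 15 (3S,6E,10S)-2,13-dihydroxy-2,6,10-trimethyltridec-6-ene-3,10-diyl diacetate, via B-alkyl-9-BBN adduct 14 (not isolated)
Conditions: 13, 9-BBN (2.2 equiv), THF, rt; then 10, Pd(dppf)Cl2 (5 mol %), AsPh3, K3PO4 (3 M aq), DMF, rt
Reagents that add atoms: none
Why: 9-BBN adds anti-Markovnikov to the only alkene of 13, and B-alkyl Suzuki–Miyaura coupling joins that sp3 carbon to the iodoalkene with retention of the E geometry.

Step 7
Reactants: 15 (3S,6E,10S)-2,13-dihydroxy-2,6,10-trimethyltridec-6-ene-3,10-diyl diacetate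
Product: 17 (3S,6E,10S,11E)-2-hydroxy-2,6,10-trimethyl-13-oxotrideca-6,11-diene-3,10-diyl diacetate, via aldehyde 16 (not isolated)
Conditions: IBX (3 equiv), DMSO/fluorobenzene, 65 °C
Reagents that add atoms: none
Why: IBX oxidises the primary alcohol to the aldehyde and then dehydrogenates it to the E-enal (IBX α,β-dehydrogenation); the tertiary alcohol, both acetates and the trisubstituted alkene are inert.

Step 8
Reactants: 17 (3S,6E,10S,11E)-2-hydroxy-2,6,10-trimethyl-13-oxotrideca-6,11-diene-3,10-diyl diacetate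
Product: 18 (2E,4S,7E,11S)-4,11-bis(acetyloxy)-12-hydroxy-4,8,12-trimethyltrideca-2,7-dienoic acid
Conditions: NaClO2, NaH2PO4, 2-methyl-2-butene, t-BuOH/H2O, 0 °C → rt
Reagents that add atoms: sodium chlorite [Na+].[O-]Cl=O
Why: Pinnick oxidation converts the enal into the enoic acid while 2-methyl-2-butene scavenges hypochlorite and protects the trisubstituted alkene.

Step 9
Reactants: 18 (2E,4S,7E,11S)-4,11-bis(acetyloxy)-12-hydroxy-4,8,12-trimethyltrideca-2,7-dienoic acid
Product: 19 2-[(3S,5aS,6S,7S,9aS)-3,7-bis(acetyloxy)-2,2,5a,7-tetramethyldecahydro-1-benzoxepin-6-yl]acetic acid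
Conditions: 9-mesityl-3,6-di-tert-butyl-10-phenylacridinium tetrafluoroborate (5 mol %), no H-atom donor, degassed DCE (0.01 M), 450 nm LEDs, rt
Reagents that add atoms: none
Why: Proposed new method: the excited acridinium oxidises only the electron-rich C7=C8 alkene to its radical cation, the C12 tertiary hydroxyl adds reversibly at the less substituted carbon (anti-Markovnikov, 7-endo) through a chair-like transition state with the C11 acetoxy group pseudo-equatorial, the resulting ring tertiary radical closes 6-exo (Giese) on the β-carbon of the acrylic acid through a chair with tether and acceptor equatorial (trans ring fusion, axial C5a methyl, equatorial C6 arm), and the α-carboxyalkyl radical takes the electron back from the acridine radical and is protonated, so the step is a reagent-free isomerisation; the closest known reaction types are acridinium-photocatalysed anti-Markovnikov alkene hydroetherification with polar radical crossover and photoinduced-electron-transfer polyene cyclisation, neither shown for an intramolecular tertiary alcohol start with a quaternary-centre-forming 6-exo finish.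

Step 10
Reactants: 9 (3S,6E)-7-iodo-2,6-dimethylhept-6-ene-2,3-diol
Product: 20 (3S,6E)-3-{[tert-butyl(dimethyl)silyl]oxy}-7-iodo-2,6-dimethylhept-6-en-2-ol
Conditions: TBSOTf (1.05 equiv), 2,6-lutidine, CH2Cl2, −78 °C
Reagents that add atoms: tert-butyldimethylsilyl trifluoromethanesulfonate CC(C)(C)[Si](C)(C)OS(=O)(=O)C(F)(F)F
Why: At −78 °C with one equivalent of silyl triflate the secondary hydroxyl is silylated ahead of the tertiary one (selective silyl ether formation).

Step 11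
Reactants: 21 2-ethenylfuran; 20 (3S,6E)-3-{[tert-butyl(dimethyl)silyl]oxy}-7-iodo-2,6-dimethylhept-6-en-2-ol
Product: 23 (3S,6E)-3-{[tert-butyl(dimethyl)silyl]oxy}-9-(furan-2-yl)-2,6-dimethylnon-6-en-2-ol, via furylethyl-9-BBN 22 (not isolated)
Conditions: 21, 9-BBN, THF, rt; then 20, Pd(dppf)Cl2 (5 mol %), AsPh3, K3PO4 (3 M aq), DMF, rt
Reagents that add atoms: none
Why: Anti-Markovnikov hydroboration of the vinyl group followed by B-alkyl Suzuki–Miyaura coupling with retention of the E-alkene geometry.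

Step 12
Reactants: 23 (3S,6E)-3-{[tert-butyl(dimethyl)silyl]oxy}-9-(furan-2-yl)-2,6-dimethylnon-6-en-2-ol
Product: 25 5-[(3E,7S)-7-{[tert-butyl(dimethyl)silyl]oxy}-8-hydroxy-4,8-dimethylnon-3-en-1-yl]-5-methoxyfuran-2(5H)-one (both C5 epimers), via methoxy hydroperoxide 24 (not isolated)
Conditions: O2, tetraphenylporphyrin (cat.), MeOH/CH2Cl2, −78 °C, visible light (1 equiv O2 uptake); then Ac2O, pyridine, 0 °C
Reagents that add atoms: dioxygen O=O; methanol CO
Why: Singlet oxygen adds [4+2] to the furan far faster than it enes the trisubstituted alkene, methanol opens the endoperoxide at the substituted carbon and Kornblum-type dehydration of the hydroperoxide gives the 5-methoxybutenolide, a masked 4-oxo-2-enoic acid whose acceptor carbon is unambiguously the β-carbon (furan photooxygenation).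

Step 13
Reactants: 25 5-[(3E,7S)-7-{[tert-butyl(dimethyl)silyl]oxy}-8-hydroxy-4,8-dimethylnon-3-en-1-yl]-5-methoxyfuran-2(5H)-one
Product: 27 2-[(3S,5aS,6S,9aS)-3-{[tert-butyl(dimethyl)silyl]oxy}-2,2,5a-trimethyl-7-oxodecahydro-1-benzoxepin-6-yl]acetic acid, via methoxy lactone 26 (not isolated)
Conditions: acridinium salt of step 9 (5 mol %), degassed DCE (0.01 M), 450 nm LEDs, rt; then LiOH, THF/H2O, rt; then 1 M HCl to pH 3
Reagents that add atoms: lithium hydroxide [Li+].[OH-]
Why: Proposed new method: the same radical-cation cascade as in step 9 (7-endo anti-Markovnikov attack of the tertiary hydroxyl with the silyloxy group pseudo-equatorial, then 6-exo Giese closure of the ring tertiary radical on the butenolide β-carbon and electron return from the acridine radical) builds the trans-fused bicycle from either ketal epimer, and saponification of the pseudo-ester unmasks the ketone and equilibrates C6 to the equatorial arm; closest known reaction types are acridinium-photocatalysed alkene hydroetherification with polar radical crossover and pseudo-ester hydrolysis.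

Step 14
Reactants: 19 2-[(3S,5aS,6S,7S,9aS)-3,7-bis(acetyloxy)-2,2,5a,7-tetramethyldecahydro-1-benzoxepin-6-yl]acetic acid; 27 2-[(3S,5aS,6S,9aS)-3-{[tert-butyl(dimethyl)silyl]oxy}-2,2,5a-trimethyl-7-oxodecahydro-1-benzoxepin-6-yl]acetic acid
Product: 28 (3S,5aS,6S,7S,9aS)-6-{2-[(3S,5aS,6S,9aS)-3-{[tert-butyl(dimethyl)silyl]oxy}-2,2,5a-trimethyl-7-oxodecahydro-1-benzoxepin-6-yl]ethyl}-2,2,5a,7-tetramethyldecahydro-1-benzoxepine-3,7-diyl diacetate
Conditions: 19 (1 equiv), 27 (3 equiv), KOH (0.1 equiv per acid), MeOH, Pt anode and cathode, undivided cell, 0.25 A cm−2, 5–10 °C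
Reagents that add atoms: none
Why: Mixed Kolbe electrolysis: anodic decarboxylation gives the two primary radicals, which couple at the electrode, and the threefold excess of 27 channels most of 19 into the cross product (homodimers are removed by chromatography); no stereocentre is touched.

Step 15
Reactants: 28 (3S,5aS,6S,7S,9aS)-6-{2-[(3S,5aS,6S,9aS)-3-{[tert-butyl(dimethyl)silyl]oxy}-2,2,5a-trimethyl-7-oxodecahydro-1-benzoxepin-6-yl]ethyl}-2,2,5a,7-tetramethyldecahydro-1-benzoxepine-3,7-diyl diacetate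
Product: 30 (3S,5aS,6S,7S,9aS)-6-{2-[(3S,5aS,6S,7R,9aS)-7-(acetyloxy)-3-{[tert-butyl(dimethyl)silyl]oxy}-2,2,5a,7-tetramethyldecahydro-1-benzoxepin-6-yl]ethyl}-2,2,5a,7-tetramethyldecahydro-1-benzoxepine-3,7-diyl diacetate, via cerium alkoxide 29 (not isolated)
Conditions: MeLi, CeCl3 (anhydrous), THF, −78 °C; then Ac2O, DMAP, −78 °C → rt
Reagents that add atoms: methyllithium [Li]C; acetic anhydride CC(=O)OC(C)=O
Why: The organocerium reagent adds to the ketone and spares the acetates at −78 °C; the axial face of C7 is blocked by the 1,3-diaxial C5a methyl, so methyl enters equatorially and gives the axial 7R alkoxide, which is acetylated in situ (chemoselective 1,2-addition, alkoxide acylation).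

Step 16
Reactants: 30 (3S,5aS,6S,7S,9aS)-6-{2-[(3S,5aS,6S,7R,9aS)-7-(acetyloxy)-3-{[tert-butyl(dimethyl)silyl]oxy}-2,2,5a,7-tetramethyldecahydro-1-benzoxepin-6-yl]ethyl}-2,2,5a,7-tetramethyldecahydro-1-benzoxepine-3,7-diyl diacetate
Product: 31 (3S,5aS,6S,7S,9aS)-6-{2-[(3S,5aS,6S,7R,9aS)-7-(acetyloxy)-3-hydroxy-2,2,5a,7-tetramethyldecahydro-1-benzoxepin-6-yl]ethyl}-2,2,5a,7-tetramethyldecahydro-1-benzoxepine-3,7-diyl diacetate
Conditions: HF·pyridine, THF/pyridine, 0 °C → rt
Reagents that add atoms: none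
Why: Fluoride-mediated desilylation frees the secondary hydroxyl without acyl migration or loss of the three acetates (silyl ether cleavage).

## Compound list

1 | methyl (2S)-oxirane-2-carboxylate | COC(=O)[C@@H]1CO1 | starting material
2 | bromomagnesium 2-[(2S)-oxiran-2-yl]propan-2-olate | CC(C)(O[Mg]Br)[C@@H]1CO1 | intermediate
3 | trimethyl({2-[(2S)-oxiran-2-yl]propan-2-yl}oxy)silane | CC(C)(O[Si](C)(C)C)[C@@H]1CO1 | intermediate
4 | trimethyl(prop-1-yn-1-yl)silane | CC#C[Si](C)(C)C | starting material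
5 | [3-(trimethylsilyl)prop-2-yn-1-yl]lithium | [Li]CC#C[Si](C)(C)C | intermediate
6 | lithium (3S)-2-methyl-7-(trimethylsilyl)-2-[(trimethylsilyl)oxy]hept-6-yn-3-olate | C[Si](C)(C)C#CCC[C@H](O[Li])C(C)(C)O[Si](C)(C)C | intermediate
7 | (3S)-2-methylhept-6-yne-2,3-diol | C#CCC[C@H](O)C(C)(C)O | intermediate
8 | [(1E,5S)-5,6-dihydroxy-2,6-dimethylhept-1-en-1-yl]dimethylalumane (hydroxyls present as aluminium alkoxides) | C[Al](C)/C=C(\C)CC[C@H](O)C(C)(C)O | intermediate
9 | (3S,6E)-7-iodo-2,6-dimethylhept-6-ene-2,3-diol | I/C=C(\C)CC[C@H](O)C(C)(C)O | intermediate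
10 | (3S,6E)-2-hydroxy-7-iodo-2,6-dimethylhept-6-en-3-yl acetate | I/C=C(\C)CC[C@H](OC(C)=O)C(C)(C)O | intermediate
11 | (3R)-3,7-dimethylocta-1,6-dien-3-yl acetate, (R)-linalyl acetate | C=C[C@](C)(OC(C)=O)CCC=C(C)C | starting material
12 | (3R)-5-(5,5-dimethyl-1,2,4-trioxolan-3-yl)-3-methylpent-1-en-3-yl acetate (trioxolane carbon unspecified) | C=C[C@](C)(OC(C)=O)CCC1OOC(C)(C)O1 | intermediate
13 | (3R)-6-hydroxy-3-methylhex-1-en-3-yl acetate | C=C[C@](C)(OC(C)=O)CCCO | intermediate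
14 | (3S)-1-(9-borabicyclo[3.3.1]nonan-9-yl)-6-hydroxy-3-methylhexan-3-yl acetate | B1(CC[C@](C)(OC(C)=O)CCCO)C2CCCC1CCC2 | intermediate
15 | (3S,6E,10S)-2,13-dihydroxy-2,6,10-trimethyltridec-6-ene-3,10-diyl diacetate | CC(C)(O)[C@@H](OC(C)=O)CC/C(C)=C/CC[C@](C)(OC(C)=O)CCCO | intermediate
16 | (3S,6E,10S)-2-hydroxy-2,6,10-trimethyl-13-oxotridec-6-ene-3,10-diyl diacetate | CC(C)(O)[C@@H](OC(C)=O)CC/C(C)=C/CC[C@](C)(OC(C)=O)CCC=O | intermediate
17 | (3S,6E,10S,11E)-2-hydroxy-2,6,10-trimethyl-13-oxotrideca-6,11-diene-3,10-diyl diacetate | CC(C)(O)[C@@H](OC(C)=O)CC/C(C)=C/CC[C@](C)(OC(C)=O)/C=C/C=O | intermediate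
18 | (2E,4S,7E,11S)-4,11-bis(acetyloxy)-12-hydroxy-4,8,12-trimethyltrideca-2,7-dienoic acid | CC(C)(O)[C@@H](OC(C)=O)CC/C(C)=C/CC[C@](C)(OC(C)=O)/C=C/C(=O)O | intermediate
19 | 2-[(3S,5aS,6S,7S,9aS)-3,7-bis(acetyloxy)-2,2,5a,7-tetramethyldecahydro-1-benzoxepin-6-yl]acetic acid | CC(=O)O[C@H]1CC[C@]2(C)[C@H](CC[C@](C)(OC(C)=O)[C@H]2CC(=O)O)OC1(C)C | intermediate
20 | (3S,6E)-3-{[tert-butyl(dimethyl)silyl]oxy}-7-iodo-2,6-dimethylhept-6-en-2-ol | I/C=C(\C)CC[C@H](O[Si](C)(C)C(C)(C)C)C(C)(C)O | intermediate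
21 | 2-ethenylfuran | C=Cc1ccco1 | starting material
22 | 9-[2-(furan-2-yl)ethyl]-9-borabicyclo[3.3.1]nonane | B1(CCc2ccco2)C2CCCC1CCC2 | intermediate
23 | (3S,6E)-3-{[tert-butyl(dimethyl)silyl]oxy}-9-(furan-2-yl)-2,6-dimethylnon-6-en-2-ol | CC(C)(O)[C@@H](O[Si](C)(C)C(C)(C)C)CC/C(C)=C/CCc1ccco1 | intermediate
24 | (3S,6E)-3-{[tert-butyl(dimethyl)silyl]oxy}-9-(5-hydroperoxy-2-methoxy-2,5-dihydrofuran-2-yl)-2,6-dimethylnon-6-en-2-ol (ring carbons unspecified) | COC1(CC/C=C(\C)CC[C@H](O[Si](C)(C)C(C)(C)C)C(C)(C)O)C=CC(OO)O1 | intermediate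
25 | 5-[(3E,7S)-7-{[tert-butyl(dimethyl)silyl]oxy}-8-hydroxy-4,8-dimethylnon-3-en-1-yl]-5-methoxyfuran-2(5H)-one (both C5 epimers) | COC1(CC/C=C(\C)CC[C@H](O[Si](C)(C)C(C)(C)C)C(C)(C)O)C=CC(=O)O1 | intermediate
26 | cyclic methoxy pseudo-ester of 27: γ-lactone closed from the C6 acetic acid arm onto a C7 methoxy ketal, oxepane centres 3S,5aS,9aS (C6 and C7 unspecified) | O=C1CC2[C@]3(C)CC[C@H](O[Si](C)(C)C(C)(C)C)C(C)(C)O[C@H]3CCC2(OC)O1 | intermediate
27 | 2-[(3S,5aS,6S,9aS)-3-{[tert-butyl(dimethyl)silyl]oxy}-2,2,5a-trimethyl-7-oxodecahydro-1-benzoxepin-6-yl]acetic acid | OC(=O)C[C@H]1[C@]2(C)CC[C@H](O[Si](C)(C)C(C)(C)C)C(C)(C)O[C@H]2CCC1=O | intermediate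
28 | (3S,5aS,6S,7S,9aS)-6-{2-[(3S,5aS,6S,9aS)-3-{[tert-butyl(dimethyl)silyl]oxy}-2,2,5a-trimethyl-7-oxodecahydro-1-benzoxepin-6-yl]ethyl}-2,2,5a,7-tetramethyldecahydro-1-benzoxepine-3,7-diyl diacetate | CC(=O)O[C@H]1CC[C@]2(C)[C@H](CC[C@](C)(OC(C)=O)[C@H]2CC[C@H]2[C@]3(C)CC[C@H](O[Si](C)(C)C(C)(C)C)C(C)(C)O[C@H]3CCC2=O)OC1(C)C | intermediate
29 | dichlorocerium 7R-alkoxide formed from 28 by methyl addition at C7 of the right half | CC(=O)O[C@H]1CC[C@]2(C)[C@H](CC[C@](C)(OC(C)=O)[C@H]2CC[C@H]2[C@]3(C)CC[C@H](O[Si](C)(C)C(C)(C)C)C(C)(C)O[C@H]3CC[C@@]2(C)O[Ce](Cl)Cl)OC1(C)C | intermediate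
30 | (3S,5aS,6S,7S,9aS)-6-{2-[(3S,5aS,6S,7R,9aS)-7-(acetyloxy)-3-{[tert-butyl(dimethyl)silyl]oxy}-2,2,5a,7-tetramethyldecahydro-1-benzoxepin-6-yl]ethyl}-2,2,5a,7-tetramethyldecahydro-1-benzoxepine-3,7-diyl diacetate | CC(=O)O[C@H]1CC[C@]2(C)[C@H](CC[C@](C)(OC(C)=O)[C@H]2CC[C@H]2[C@]3(C)CC[C@H](O[Si](C)(C)C(C)(C)C)C(C)(C)O[C@H]3CC[C@@]2(C)OC(C)=O)OC1(C)C | intermediate
31 | (3S,5aS,6S,7S,9aS)-6-{2-[(3S,5aS,6S,7R,9aS)-7-(acetyloxy)-3-hydroxy-2,2,5a,7-tetramethyldecahydro-1-benzoxepin-6-yl]ethyl}-2,2,5a,7-tetramethyldecahydro-1-benzoxepine-3,7-diyl diacetate (CNP0169816.2) | CC(=O)O[C@H]1CC[C@]2(C)[C@H](CC[C@](C)(OC(C)=O)[C@H]2CC[C@H]2[C@]3(C)CC[C@H](O)C(C)(C)O[C@H]3CC[C@@]2(C)OC(C)=O)OC1(C)C | target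

## Count and risks

Total step count: 16. Longest linear sequence: 11 steps (1, 2, 3, 4, 6, 7, 8, 9, 14, 15, 16).

Most likely to fail:

**Step 9 (the new cascade; step 13 uses the same method).** The tertiary alcohol may add too slowly to the radical cation, and in the left half the C4 methyl ends up syn-axial to the C5a methyl, which may erode the trans selectivity. Fallback with known reactions, setting out from 18 and coming back at 19:
- Ketohydroxylation of the trisubstituted alkene (RuCl3 cat., Oxone (2KHSO5·KHSO4·K2SO4), NaHCO3, EtOAc/MeCN/H2O) gives the α-ketol (2E,4S,11S)-4,11-bis(acetyloxy)-8,12-dihydroxy-4,8,12-trimethyl-7-oxotridec-2-enoic acid F1 (both C8 epimers are used).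
- Reductive etherification of the C7 ketone with the C12 hydroxyl (Et3SiH, TMSOTf, CH2Cl2, −78 °C) closes the oxepane and sets the ring CH–O centre by axial hydride delivery, giving (2E,4S)-4-(acetyloxy)-6-[(2S,6S)-6-(acetyloxy)-3-hydroxy-3,7,7-trimethyloxepan-2-yl]-4-methylhex-2-enoic acid F2.
- Acylation of the tertiary ring alcohol (methyl chlorooxoacetate, pyridine, DMAP) gives the methyl oxalate of that alcohol F3.
- Bu3SnH, AIBN (toluene, 100 °C, slow addition) fragments the oxalate to the same ring tertiary radical, which closes 6-exo on the acrylic acid to give 19.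

**Step 14 (mixed Kolbe coupling).** The coupling is statistical and the hindered primary radicals may couple poorly. Fallback, setting out from 27 and 19 and coming back at 28:
- Oxidative decarboxylation of 27 (Pb(OAc)4, Cu(OAc)2, pyridine, benzene, 80 °C) gives the exocyclic enone (3S,5aS,9aS)-3-{[tert-butyl(dimethyl)silyl]oxy}-2,2,5a-trimethyl-6-methylideneoctahydro-1-benzoxepin-7(2H)-one F4.
- Photoredox decarboxylative Giese addition of 19 to this enone (Ir[dF(CF3)ppy]2(dtbbpy)PF6 1 mol %, K2HPO4, DMF, blue LEDs) forms the same central bond cross-selectively; protonation and equilibration of the enolate put the C6 chain equatorial and give 28.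

**Step 15 (ketone methylation beside two acetates, then in situ acetylation of a hindered axial alkoxide).** Fallback, setting out from 28 and coming back at 30:
- Methanolysis of both acetates (NaOMe, MeOH, 40 °C) gives the diol ketone (3S,5aS,6S,9aS)-3-{[tert-butyl(dimethyl)silyl]oxy}-6-{2-[(3S,5aS,6S,7S,9aS)-3,7-dihydroxy-2,2,5a,7-tetramethyldecahydro-1-benzoxepin-6-yl]ethyl}-2,2,5a-trimethyloctahydro-1-benzoxepin-7(2H)-one F5.
- Excess MeMgBr (THF, −78 → 0 °C) adds equatorially to give the triol (3S,5aS,6S,7S,9aS)-6-{2-[(3S,5aS,6S,7R,9aS)-3-{[tert-butyl(dimethyl)silyl]oxy}-7-hydroxy-2,2,5a,7-tetramethyldecahydro-1-benzoxepin-6-yl]ethyl}-2,2,5a,7-tetramethyldecahydro-1-benzoxepine-3,7-diol F6.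
- Exhaustive acetylation (Ac2O, Et3N, DMAP, 60 °C) gives 30.

Further compounds
F1 | step 9 | (2E,4S,11S)-4,11-bis(acetyloxy)-8,12-dihydroxy-4,8,12-trimethyl-7-oxotridec-2-enoic acid (C8 epimers) | CC(C)(O)[C@@H](OC(C)=O)CCC(C)(O)C(=O)CC[C@](C)(OC(C)=O)/C=C/C(=O)O
F2 | step 9 | (2E,4S)-4-(acetyloxy)-6-[(2S,6S)-6-(acetyloxy)-3-hydroxy-3,7,7-trimethyloxepan-2-yl]-4-methylhex-2-enoic acid (C3 of the oxepane unspecified) | CC(=O)O[C@H]1CCC(C)(O)[C@H](CC[C@](C)(OC(C)=O)/C=C/C(=O)O)OC1(C)C
F3 | step 9 | (2E,4S)-4-(acetyloxy)-6-[(2S,6S)-6-(acetyloxy)-3-{[methoxy(oxo)acetyl]oxy}-3,7,7-trimethyloxepan-2-yl]-4-methylhex-2-enoic acid | CC(=O)O[C@H]1CCC(C)(OC(=O)C(=O)OC)[C@H](CC[C@](C)(OC(C)=O)/C=C/C(=O)O)OC1(C)C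
F4 | step 14 | (3S,5aS,9aS)-3-{[tert-butyl(dimethyl)silyl]oxy}-2,2,5a-trimethyl-6-methylideneoctahydro-1-benzoxepin-7(2H)-one | C=C1[C@]2(C)CC[C@H](O[Si](C)(C)C(C)(C)C)C(C)(C)O[C@H]2CCC1=O
F5 | step 15 | (3S,5aS,6S,9aS)-3-{[tert-butyl(dimethyl)silyl]oxy}-6-{2-[(3S,5aS,6S,7S,9aS)-3,7-dihydroxy-2,2,5a,7-tetramethyldecahydro-1-benzoxepin-6-yl]ethyl}-2,2,5a-trimethyloctahydro-1-benzoxepin-7(2H)-one | O[C@H]1CC[C@]2(C)[C@H](CC[C@](C)(O)[C@H]2CC[C@H]2[C@]3(C)CC[C@H](O[Si](C)(C)C(C)(C)C)C(C)(C)O[C@H]3CCC2=O)OC1(C)C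
F6 | step 15 | (3S,5aS,6S,7S,9aS)-6-{2-[(3S,5aS,6S,7R,9aS)-3-{[tert-butyl(dimethyl)silyl]oxy}-7-hydroxy-2,2,5a,7-tetramethyldecahydro-1-benzoxepin-6-yl]ethyl}-2,2,5a,7-tetramethyldecahydro-1-benzoxepine-3,7-diol | O[C@H]1CC[C@]2(C)[C@H](CC[C@](C)(O)[C@H]2CC[C@H]2[C@]3(C)CC[C@H](O[Si](C)(C)C(C)(C)C)C(C)(C)O[C@H]3CC[C@@]2(C)O)OC1(C)C
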